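**Retrosynthetic overview**

1. The strategy rests on the erythro pair C7/C8. C7 is the acetoxy-bearing benzylic carbon on ring C and C8 its methyl-bearing neighbour, bound through oxygen to C4 of ring B; the pair is the result of anti addition across the E-propenyl group of isoelemicin.
2. Target ⇒ Mitsunobu etherification (inversion at C8′) of the ring A phenol, (E)-2,6-dimethoxy-4-propenylphenol from methoxyeugenol, with an (S)-2-hydroxypropyl group on ring B.
3. Ring B–O8 aryl ether ⇒ O-methylation, aromatisation and rhodium-carbenoid O–H insertion of a 5-substituted 2-diazocyclohexane-1,3-dione into the C8 hydroxyl of the erythro hydroxy acetate; no base is used and the C8–O bond is never broken.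
4. Hydroxy acetate ⇒ invertive acetolysis at C7 of the (2R,3R)-epoxide ⇒ Shi epoxidation of (E)-isoelemicin ⇒ 3,4,5-trimethoxybenzaldehyde. Diazo dione ⇒ Birch reduction route from 1-bromo-3,5-dimethoxybenzene and (S)-propylene oxide.
5. Ring order: the oxirane is closed first and opened in the next step. Rings A and C are bought as arenes. Ring B is bought aromatic, carried as a cyclohexane-1,3-dione and re-aromatised once the O8 ether is in place.

Key step: step 3

Remark: C7/C8 denote the acetoxy carbon and its methyl-bearing neighbour on the ring C side chain, C7′/C8′ the CH2 and the oxygenated CH on the ring B side chain; the target is (7S,8R,8′R). Compound 14 is a tautomerising vinylogous acid, so its side-chain-bearing ring carbon is drawn without a descriptor.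

**Route**

Step 1
Reactants: 1 3,4,5-trimethoxybenzaldehyde
Product: 2 1-(3,4,5-trimethoxyphenyl)propan-1-ol (racemic)
Conditions: EtMgBr, THF, 0 °C to rt; aq. NH4Cl
Reagents that add atoms: ethylmagnesium bromide, CC[Mg]Br
Why: Grignard 1,2-addition to a non-enolisable aromatic aldehyde gives the benzylic alcohol, whose configuration is irrelevant because this carbon becomes sp2 in the next step.

Step 2
Reactants: 2 1-(3,4,5-trimethoxyphenyl)propan-1-ol
Product: 3 (E)-isoelemicin, 1,2,3-trimethoxy-5-[(E)-prop-1-en-1-yl]benzene
Conditions: TsOH·H2O (cat.), toluene, reflux, Dean–Stark, dilute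
Reagents that add atoms: none
Why: Acid-catalysed E1 dehydration through the benzylic cation is under thermodynamic control and should give the conjugated E-alkene, any Z isomer being removed on AgNO3-impregnated silica before the stereodefining step.

Step 3
Reactants: 3 (E)-isoelemicin
Product: 4 (2R,3R)-2-methyl-3-(3,4,5-trimethoxyphenyl)oxirane
Conditions: D-fructose-derived Shi ketone (1,2:4,5-di-O-isopropylidene-D-erythro-2,3-hexodiulo-2,6-pyranose, 30 mol%), KHSO5 (as 2KHSO5·KHSO4·K2SO4), K2CO3, Bu4NHSO4 (cat.), MeCN–CH2(OMe)2, aq. Na2B4O7 buffer, pH 10.5, 0 °C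
Reagents that add atoms: potassium peroxymonosulfate (KHSO5), [K+].[O-]S(=O)(=O)OO
Why: KHSO5 converts the ketone into a chiral dioxirane that transfers one oxygen atom to the alkene through a concerted spiro transition state; this is the Shi asymmetric epoxidation, and trans-β-methylstyrenes are its best-behaved substrate class. The oxirane is the only ring closed, by a single [2+1] oxygen-atom transfer that forms the C7–O and C8–O bonds together. Both new stereocentres, C7 and C8, are set by the catalyst: the alkene meets the dioxirane face remote from the fused acetonide, which for the D-fructose-derived ketone should give the (2R,3R)-epoxide, while the trans relationship is carried over stereospecifically from the E-alkene. The step needs facial selectivity, secured by the planar, aryl-conjugated E-disubstituted alkene that fits the spiro model, and chemoselectivity for the alkene over the electron-rich ring, secured by the mild electrophilicity of the dioxirane. At pH 10.5 Baeyer–Villiger loss of the catalyst and acid opening of the product are held back, and the twisted para methoxy group of ring C keeps the epoxide stable enough for isolation on Et3N-deactivated silica.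

Step 4
Reactants: 4 (2R,3R)-2-methyl-3-(3,4,5-trimethoxyphenyl)oxirane
Product: 5 (1S,2R)-2-hydroxy-1-(3,4,5-trimethoxyphenyl)propyl acetate
Conditions: AcOH, KOAc, 25–40 °C; cold pH 7 work-up, used without delay
Reagents that add atoms: acetic acid, CC(=O)O
Why: Buffered acetolysis is a borderline SN2 epoxide opening in which acetate attacks the hydrogen-bond-activated oxirane at benzylic C7 from the rear, so C7 is inverted (R to S) while the C8–O bond and its R configuration stay untouched, giving the erythro hydroxy acetate; the buffer and the weakly cation-stabilising trimethoxyphenyl ring should suppress ionisation.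

Step 5
Reactants: 6 1-bromo-3,5-dimethoxybenzene; 7 (S)-propylene oxide
Product: 9 (S)-1-(3,5-dimethoxyphenyl)propan-2-ol, via 3,5-dimethoxyphenylmagnesium bromide 8 (not isolated)
Conditions: Mg, THF, reflux; then CuI (copper monoiodide, 10 mol%), 7, −30 to 0 °C; aq. NH4Cl
Reagents that add atoms: none
Why: Grignard formation followed by copper-catalysed SN2 opening of the epoxide at its unsubstituted carbon leaves the stereocentre of (S)-propylene oxide untouched.

Step 6
Reactants: 9 (S)-1-(3,5-dimethoxyphenyl)propan-2-ol
Product: 10 (S)-1-(3,5-dimethoxyphenyl)-2-(triisopropylsilyloxy)propane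
Conditions: TIPSOTf, 2,6-lutidine, CH2Cl2, 0 °C to rt
Reagents that add atoms: triisopropylsilyl trifluoromethanesulfonate, CC(C)[Si](OS(=O)(=O)C(F)(F)F)(C(C)C)C(C)C
Why: O-silylation with a silyl triflate and a hindered base installs a triisopropylsilyl ether that should survive dissolving metal, aqueous acid, carbenoid, oxidant and carbonate base.

Step 7
Reactants: 10 (S)-1-(3,5-dimethoxyphenyl)-2-(triisopropylsilyloxy)propane
Product: 12 5-[(S)-2-(triisopropylsilyloxy)propyl]cyclohexane-1,3-dione, via bis-enol-ether diene 11 (not isolated)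
Conditions: Li, NH3 (l), THF, t-BuOH, −78 °C; NH4Cl; then 1 M HCl, THF, rt
Reagents that add atoms: water, O
Why: Birch reduction of the resorcinol dimethyl ether protonates the carbon between the methoxy groups and the alkyl-bearing carbon to give the 1,5-dimethoxy-1,4-diene, and acid hydrolysis of both enol ethers unmasks the symmetrical 1,3-dione without touching the remote stereocentre.

Step 8
Reactants: 12 5-[(S)-2-(triisopropylsilyloxy)propyl]cyclohexane-1,3-dione
Product: 13 2-diazo-5-[(S)-2-(triisopropylsilyloxy)propyl]cyclohexane-1,3-dione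
Conditions: p-ABSA, Et3N, MeCN, 0 °C to rt
Reagents that add atoms: 4-acetamidobenzenesulfonyl azide, CC(=O)Nc1ccc(cc1)S(=O)(=O)N=[N+]=[N-]
Why: Regitz diazo transfer to the acidic C2 position of a 1,3-dione is a standard, high-yielding operation.

Step 9
Reactants: 5 (1S,2R)-2-hydroxy-1-(3,4,5-trimethoxyphenyl)propyl acetate; 13 2-diazo-5-[(S)-2-(triisopropylsilyloxy)propyl]cyclohexane-1,3-dione
Product: 14 2-{[(1S,2R)-1-acetoxy-1-(3,4,5-trimethoxyphenyl)propan-2-yl]oxy}-3-hydroxy-5-[(S)-2-(triisopropylsilyloxy)propyl]cyclohex-2-en-1-one (enol form of the 2-alkoxy-1,3-dione)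
Conditions: Rh2(OAc)4 (2 mol%), fluorobenzene, 40 °C, slow addition of 13 (1.5 equiv)
Reagents that add atoms: none
Why: In this rhodium-carbenoid O–H insertion the electrophilic acceptor–acceptor carbenoid is captured by the hydroxyl oxygen (oxonium ylide, then proton shift) faster than by the acetate carbonyl or the flanked arene positions, under neutral conditions that allow no acetyl migration, and as the C8–O bond is not broken C8 keeps its R configuration.

Step 10
Reactants: 14 the 2-alkoxy-1,3-dione enol
Product: 15 (1S,2R)-2-{2,6-dihydroxy-4-[(S)-2-(triisopropylsilyloxy)propyl]phenoxy}-1-(3,4,5-trimethoxyphenyl)propyl acetate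
Conditions: DDQ (1.2 equiv), 1,4-dioxane, 80 °C
Reagents that add atoms: none
Why: DDQ dehydrogenation of the enolised cyclohexane-1,3-dione (hydride loss from C4, proton loss from C5, tautomerisation) is an oxidative aromatisation to the 2-alkoxyresorcinol that does not involve the acetate, the silyl ether or the three side-chain stereocentres.

Step 11
Reactants: 15 the 2-alkoxyresorcinol
Product: 16 (1S,2R)-2-{2,6-dimethoxy-4-[(S)-2-(triisopropylsilyloxy)propyl]phenoxy}-1-(3,4,5-trimethoxyphenyl)propyl acetate
Conditions: MeI, K2CO3, acetone, 40 °C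
Reagents that add atoms: iodomethane, CI
Why: Williamson O-methylation of both phenols under anhydrous carbonate is safe for the C7 acetate because O8 is now an ether and no neighbouring hydroxyl remains to accept the acetyl group.

Step 12
Reactants: 16 the silyl ether
Product: 17 (1S,2R)-2-{4-[(S)-2-hydroxypropyl]-2,6-dimethoxyphenoxy}-1-(3,4,5-trimethoxyphenyl)propyl acetate
Conditions: HF·pyridine, THF–pyridine, 0 °C to rt
Reagents that add atoms: none
Why: Fluoride desilylation under weakly acidic conditions cleaves only the Si–O bond, so the benzylic acetate, the aryl ethers and the carbinol configuration are retained.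

Step 13
Reactants: 18 4-allyl-2,6-dimethoxyphenol (methoxyeugenol)
Product: 19 (E)-2,6-dimethoxy-4-(prop-1-en-1-yl)phenol
Conditions: RuHCl(CO)(PPh3)3 (1 mol%), toluene, 80 °C
Reagents that add atoms: none
Why: Metal-hydride-catalysed alkene isomerisation (hydrometalation, β-hydride elimination) moves the double bond into conjugation and should favour the E isomer, residual Z isomer being removed on AgNO3-impregnated silica.

Step 14
Reactants: 17 the (S)-alcohol; 19 (E)-2,6-dimethoxy-4-(prop-1-en-1-yl)phenol
Product: 20 (1S,2R)-2-{4-[(R)-2-{2,6-dimethoxy-4-[(E)-prop-1-en-1-yl]phenoxy}propyl]-2,6-dimethoxyphenoxy}-1-(3,4,5-trimethoxyphenyl)propyl acetate (CNP0157869.1)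
Conditions: PPh3, DIAD, THF, 0 °C to rt
Reagents that add atoms: none
Why: In this Mitsunobu etherification the alcohol is activated as its alkoxyphosphonium ion and displaced by the phenoxide in an SN2 step, which inverts C8′ from S to R under neutral conditions that spare the acetate and the E-alkene.

**Compound list**

1 | 3,4,5-trimethoxybenzaldehyde | COc1cc(C=O)cc(OC)c1OC | starting material
2 | 1-(3,4,5-trimethoxyphenyl)propan-1-ol (racemic) | CCC(O)c1cc(OC)c(OC)c(OC)c1 | intermediate
3 | (E)-isoelemicin | C/C=C/c1cc(OC)c(OC)c(OC)c1 | intermediate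
4 | (2R,3R)-2-methyl-3-(3,4,5-trimethoxyphenyl)oxirane | C[C@H]1O[C@@H]1c1cc(OC)c(OC)c(OC)c1 | intermediate
5 | (1S,2R)-2-hydroxy-1-(3,4,5-trimethoxyphenyl)propyl acetate | O[C@H](C)[C@@H](OC(C)=O)c1cc(OC)c(OC)c(OC)c1 | intermediate
6 | 1-bromo-3,5-dimethoxybenzene | COc1cc(Br)cc(OC)c1 | starting material
7 | (S)-propylene oxide | C[C@H]1CO1 | starting material
8 | 3,5-dimethoxyphenylmagnesium bromide | COc1cc([Mg]Br)cc(OC)c1 | intermediate
9 | (S)-1-(3,5-dimethoxyphenyl)propan-2-ol | C[C@H](O)Cc1cc(OC)cc(OC)c1 | intermediate
10 | (S)-1-(3,5-dimethoxyphenyl)-2-(triisopropylsilyloxy)propane | C[C@H](O[Si](C(C)C)(C(C)C)C(C)C)Cc1cc(OC)cc(OC)c1 | intermediate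
11 | 1,5-dimethoxy-3-[(S)-2-(triisopropylsilyloxy)propyl]cyclohexa-1,4-diene | C[C@H](O[Si](C(C)C)(C(C)C)C(C)C)CC1C=C(OC)CC(OC)=C1 | intermediate
12 | 5-[(S)-2-(triisopropylsilyloxy)propyl]cyclohexane-1,3-dione | C[C@H](O[Si](C(C)C)(C(C)C)C(C)C)CC1CC(=O)CC(=O)C1 | intermediate
13 | 2-diazo-5-[(S)-2-(triisopropylsilyloxy)propyl]cyclohexane-1,3-dione | C[C@H](O[Si](C(C)C)(C(C)C)C(C)C)CC1CC(=O)C(=[N+]=[N-])C(=O)C1 | intermediate
14 | 2-{[(1S,2R)-1-acetoxy-1-(3,4,5-trimethoxyphenyl)propan-2-yl]oxy}-3-hydroxy-5-[(S)-2-(triisopropylsilyloxy)propyl]cyclohex-2-en-1-one | C[C@H](O[Si](C(C)C)(C(C)C)C(C)C)CC1CC(=O)C(O[C@H](C)[C@@H](OC(C)=O)c2cc(OC)c(OC)c(OC)c2)=C(O)C1 | intermediate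
15 | (1S,2R)-2-{2,6-dihydroxy-4-[(S)-2-(triisopropylsilyloxy)propyl]phenoxy}-1-(3,4,5-trimethoxyphenyl)propyl acetate | C[C@H](O[Si](C(C)C)(C(C)C)C(C)C)Cc1cc(O)c(O[C@H](C)[C@@H](OC(C)=O)c2cc(OC)c(OC)c(OC)c2)c(O)c1 | intermediate
16 | (1S,2R)-2-{2,6-dimethoxy-4-[(S)-2-(triisopropylsilyloxy)propyl]phenoxy}-1-(3,4,5-trimethoxyphenyl)propyl acetate | C[C@H](O[Si](C(C)C)(C(C)C)C(C)C)Cc1cc(OC)c(O[C@H](C)[C@@H](OC(C)=O)c2cc(OC)c(OC)c(OC)c2)c(OC)c1 | intermediate
17 | (1S,2R)-2-{4-[(S)-2-hydroxypropyl]-2,6-dimethoxyphenoxy}-1-(3,4,5-trimethoxyphenyl)propyl acetate | C[C@H](O)Cc1cc(OC)c(O[C@H](C)[C@@H](OC(C)=O)c2cc(OC)c(OC)c(OC)c2)c(OC)c1 | intermediate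
18 | 4-allyl-2,6-dimethoxyphenol (methoxyeugenol) | C=CCc1cc(OC)c(O)c(OC)c1 | starting material
19 | (E)-2,6-dimethoxy-4-(prop-1-en-1-yl)phenol | C/C=C/c1cc(OC)c(O)c(OC)c1 | intermediate
20 | CNP0157869.1, (7S,8R,8′R) | C/C=C/c1cc(OC)c(O[C@H](C)Cc2cc(OC)c(O[C@H](C)[C@@H](OC(C)=O)c3cc(OC)c(OC)c(OC)c3)c(OC)c2)c(OC)c1 | target

**Step count and risks**

Total steps: 14. Longest linear sequence: 9 steps (steps 1, 2, 3, 4, 9, 10, 11, 12, 14; the branch through steps 5–8 is equally long).

Steps most likely to fail:

1. Step 10, oxidative aromatisation. DDQ may over-oxidise the electron-rich resorcinol as it forms, or abstract hydride from the ring B benzylic CH2 that lies para to the ether oxygen, or dehydrogenate the enol too slowly. The fallback sets out from 14 and separates enol capping from dehydrogenation. The vinylogous acid is O-methylated (Me2SO4, K2CO3, acetone) to the 2-alkoxy-3-methoxycyclohex-2-en-1-one F1, formed as ring epimers that converge later. F1 is an ordinary cyclohexenone and is dehydrogenated by palladium-catalysed aerobic oxidation (Pd(OCOCF3)2, 2-(dimethylamino)pyridine, TsOH, O2, DMSO, 80 °C) to the 2-alkoxy-3-methoxyphenol F2. Methylation of F2 (MeI, K2CO3, acetone) comes back to the route at 16.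

2. Step 14, Mitsunobu etherification. The activated homobenzylic alcohol may eliminate to the conjugated propenyl arene while the hindered, weakly acidic di-ortho-methoxy phenol attacks slowly. The fallback sets out from 17 and uses purchased syringaldehyde (4-hydroxy-3,5-dimethoxybenzaldehyde), a considerably more acidic phenol, in the same coupling (PPh3, DIAD, toluene). This gives, with the same inversion at C8′, the aryl ether aldehyde F3. Takai–Utimoto ethylidenation (CrCl2, CH3CHI2, THF, rt) then converts the formyl group into the E-propenyl group without touching the acetate and comes back to the route at 20.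

3. Step 4, epoxide acetolysis. Partial ionisation at C7 would erode the erythro selectivity, competing attack at C8 would give the regioisomer, and 1,2-acetyl migration during isolation would interconvert the regioisomers; the last two together would lower the enantiomeric purity. The fallback sets out from 4 and opens the epoxide without protic acid: Ac2O with catalytic Bu4NOAc (60–80 °C), where acetate attacks in an SN2 step and the alkoxide is acetylated at once, gives the erythro diacetate F4. Candida antarctica lipase B (pH 7 phosphate buffer, MTBE) should then hydrolyse the less hindered, R-configured C8 acetate and leave the benzylic C7 acetate, coming back to the route at 5. The enzyme should also discriminate against the enantiomeric diacetate that C8 attack would give.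

**Further compounds**

F1 | step 10 | 2-{[(1S,2R)-1-acetoxy-1-(3,4,5-trimethoxyphenyl)propan-2-yl]oxy}-3-methoxy-5-[(S)-2-(triisopropylsilyloxy)propyl]cyclohex-2-en-1-one | C[C@H](O[Si](C(C)C)(C(C)C)C(C)C)CC1CC(=O)C(O[C@H](C)[C@@H](OC(C)=O)c2cc(OC)c(OC)c(OC)c2)=C(OC)C1
F2 | step 10 | (1S,2R)-2-{2-hydroxy-6-methoxy-4-[(S)-2-(triisopropylsilyloxy)propyl]phenoxy}-1-(3,4,5-trimethoxyphenyl)propyl acetate | C[C@H](O[Si](C(C)C)(C(C)C)C(C)C)Cc1cc(O)c(O[C@H](C)[C@@H](OC(C)=O)c2cc(OC)c(OC)c(OC)c2)c(OC)c1
F3 | step 14 | (1S,2R)-2-{4-[(R)-2-(4-formyl-2,6-dimethoxyphenoxy)propyl]-2,6-dimethoxyphenoxy}-1-(3,4,5-trimethoxyphenyl)propyl acetate | O=Cc1cc(OC)c(O[C@H](C)Cc2cc(OC)c(O[C@H](C)[C@@H](OC(C)=O)c3cc(OC)c(OC)c(OC)c3)c(OC)c2)c(OC)c1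
F4 | step 4 | (1S,2R)-1-(3,4,5-trimethoxyphenyl)propane-1,2-diyl diacetate | CC(=O)O[C@H](C)[C@@H](OC(C)=O)c1cc(OC)c(OC)c(OC)c1
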